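**Plan**

1. Retrosynthetic cuts, in order: the C4 carbinol centre (back to the C4 ketone, then to the C4-epimeric alcohol); the C4–O and C3–H bonds (back to a C3=C4 alkene); the ester C–O bond; and last, in one stroke, the ring bonds O1–C2 and C3–C4.
2. Enabling feature: with the exocyclic carbon on C3 at the aldehyde level, ring oxygen O1 sits on its β-carbon C2 and C4 is its aldol carbon. The O1–C5–C4 unit is then glycolaldehyde, and C2–C3–CHO with its aryl group is 3,4-dimethoxycinnamaldehyde.
3. Forward: an amine-catalysed oxa-Michael/aldol condensation closes the oxolane (as a 2,5-dihydrofuran), the only ring made in the route; both arenes are bought. Reduction and acylation attach the 3,4-dimethoxybenzoate; hydroboration, oxidation to the ketone and hydride reduction finish the ring.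
4. Stereochemistry: C2 from the (S)-diarylprolinol silyl ether catalyst; C3 from borane delivering H anti to the C2 aryl group (CH2O ends cis to aryl); C4 from bulky hydride attack on the ketone anti to both cis substituents.
5. The aldol hydroxyl is given up on purpose in the key step, because C3 must receive its hydrogen from the face opposite the aryl group, which an aldol closure cannot deliver.

Key step: step 1

Remark on the chemistry: the target SMILES encodes the all-cis isomer (aryl, acyloxymethyl and hydroxyl on one face of the oxolane), (2S,3R,4S); the route is planned for that isomer.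

**Step 1**
Reactants: 1 (E)-3-(3,4-dimethoxyphenyl)prop-2-enal; 2 glycolaldehyde dimer (1,4-dioxane-2,5-diol)
Product: 5 (2R)-2-(3,4-dimethoxyphenyl)-2,5-dihydrofuran-3-carbaldehyde, via glycolaldehyde monomer 3 (not isolated), via aldol adduct 4 (not isolated)
Conditions: 2 (0.6 equiv; each molecule cracks in solution to two molecules of monomer 3), (S)-2-[diphenyl(trimethylsilyloxy)methyl]pyrrolidine (20 mol %), 2-nitrobenzoic acid (20 mol %), 4 Å molecular sieves, toluene, rt then 40 °C until 4 is consumed
Reagents that add atoms: none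
Why: Condensation of 1 with the secondary amine gives an E-configured, s-trans iminium ion; the hydroxyl of monomeric glycolaldehyde 3 adds to its β-carbon (O1–C2 bond), the resulting enamine attacks the tethered aldehyde (C3–C4 bond), and dehydration through the enamine followed by hydrolysis releases 5, water and the amine. The reaction type is the aminocatalytic domino oxa-Michael/aldol condensation known for salicylaldehydes (giving 2H-chromene-3-carbaldehydes), for dihydroxyacetone dimer and, in the sulfur series, for mercaptoacetaldehyde dimer. The oxolane ring closes in the aldol event as a 5-(enolexo)-exo-trig cyclisation. C2 is the only stereocentre that survives: the CPh2OSiMe3 group shields the Re face of the β-carbon, so oxygen should enter from the Si face and give the spatial arrangement of C2 in 12 (labelled 2R in 5 only because C3 outranks the aryl group there); the C3 and C4 centres of 4 are erased by the dehydration. The step needs 1,4- rather than 1,2-addition of the alcohol and O- rather than C-nucleophilic behaviour of glycolaldehyde: acetal formation and the oxa-Michael step are reversible while the intramolecular aldol/dehydration is irreversible, 1 has no α-hydrogen that could make it an enamine donor and so can only be the acceptor, and slow release of 3 from dimer 2 limits its self-aldolisation.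

**Step 2**
Reactants: 5 (2R)-2-(3,4-dimethoxyphenyl)-2,5-dihydrofuran-3-carbaldehyde
Product: 6 [(2R)-2-(3,4-dimethoxyphenyl)-2,5-dihydrofuran-3-yl]methanol
Conditions: NaBH4, CeCl3·7H2O, MeOH, −20 °C
Reagents that add atoms: none
Why: Luche reduction should add hydride 1,2 to the conjugated aldehyde, leaving the ring alkene and the C2 stereocentre untouched.

**Step 3**
Reactants: 6 [(2R)-2-(3,4-dimethoxyphenyl)-2,5-dihydrofuran-3-yl]methanol; 7 3,4-dimethoxybenzoyl chloride
Product: 8 [(2R)-2-(3,4-dimethoxyphenyl)-2,5-dihydrofuran-3-yl]methyl 3,4-dimethoxybenzoate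
Conditions: Et3N, 4-(dimethylamino)pyridine (10 mol %), CH2Cl2, 0 °C to rt
Reagents that add atoms: none
Why: Acylation of the only hydroxyl group under nucleophilic (Steglich-type) acyl-transfer catalysis installs the final ester early, so no protecting group is needed.

**Step 4**
Reactants: 8 [(2R)-2-(3,4-dimethoxyphenyl)-2,5-dihydrofuran-3-yl]methyl 3,4-dimethoxybenzoate
Product: 10 [(2S,3R,4R)-2-(3,4-dimethoxyphenyl)-4-hydroxyoxolan-3-yl]methyl 3,4-dimethoxybenzoate, via alkylborane 9 (not isolated)
Conditions: BH3·THF, THF, 0 °C; then NaBO3·4H2O, THF/H2O, rt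
Reagents that add atoms: sodium perborate tetrahydrate, [Na+].[O-]B1OO1.O.O.O.O (hydroxyl oxygen); borane–tetrahydrofuran, B.C1CCOC1 (boron of 9 only)
Why: Hydroboration–oxidation: borane should add syn across C3=C4 from the face opposite the C2 aryl group with boron on the less substituted C4, so H enters C3 anti to the aryl group (CH2O cis to it, 3R), and C–B oxidation with retention by the mild, ester-compatible perborate gives the 4R alcohol, trans to both neighbours, which steps 5 and 6 correct.

**Step 5**
Reactants: 10 [(2S,3R,4R)-2-(3,4-dimethoxyphenyl)-4-hydroxyoxolan-3-yl]methyl 3,4-dimethoxybenzoate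
Product: 11 [(2S,3S)-2-(3,4-dimethoxyphenyl)-4-oxooxolan-3-yl]methyl 3,4-dimethoxybenzoate
Conditions: Dess–Martin periodinane (1,1,1-triacetoxy-1,1-dihydro-1,2-benziodoxol-3(1H)-one), NaHCO3, CH2Cl2, 0 °C; crude 11 used at once
Reagents that add atoms: none
Why: Dess–Martin oxidation under buffered, non-basic conditions should give the ketone without time for C3 to epimerise or the β-acyloxy group to eliminate.

**Step 6**
Reactants: 11 [(2S,3S)-2-(3,4-dimethoxyphenyl)-4-oxooxolan-3-yl]methyl 3,4-dimethoxybenzoate
Product: 12 [(2S,3R,4S)-2-(3,4-dimethoxyphenyl)-4-hydroxyoxolan-3-yl]methyl 3,4-dimethoxybenzoate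
Conditions: Li[HB(sec-Bu)3] (L-Selectride), THF, −78 °C; then saturated aqueous NH4Cl at −78 °C
Reagents that add atoms: none
Why: Diastereoselective ketone reduction with a bulky trialkylborohydride: hydride should attack C4 from the face opposite the cis-disposed C3 acyloxymethyl and C2 aryl groups, giving the all-cis 4S alcohol, and the aryl ester should survive at −78 °C.

**Compound list**

1 | (E)-3-(3,4-dimethoxyphenyl)prop-2-enal (3,4-dimethoxycinnamaldehyde) | COc1ccc(/C=C/C=O)cc1OC | starting material
2 | glycolaldehyde dimer (1,4-dioxane-2,5-diol) | OC1COC(O)CO1 | starting material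
3 | glycolaldehyde (2-hydroxyacetaldehyde), monomer | OCC=O | intermediate (not isolated)
4 | (2S)-2-(3,4-dimethoxyphenyl)-4-hydroxyoxolane-3-carbaldehyde, aldol adduct, mixture at C3 and C4 | O=CC1C(O)CO[C@@H]1c1ccc(OC)c(OC)c1 | intermediate (not isolated)
5 | (2R)-2-(3,4-dimethoxyphenyl)-2,5-dihydrofuran-3-carbaldehyde | O=CC1=CCO[C@@H]1c1ccc(OC)c(OC)c1 | intermediate
6 | [(2R)-2-(3,4-dimethoxyphenyl)-2,5-dihydrofuran-3-yl]methanol | OCC1=CCO[C@@H]1c1ccc(OC)c(OC)c1 | intermediate
7 | 3,4-dimethoxybenzoyl chloride | COc1ccc(C(Cl)=O)cc1OC | starting material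
8 | [(2R)-2-(3,4-dimethoxyphenyl)-2,5-dihydrofuran-3-yl]methyl 3,4-dimethoxybenzoate | COc1ccc(C(=O)OCC2=CCO[C@@H]2c2ccc(OC)c(OC)c2)cc1OC | intermediate
9 | [(2S,3S,4R)-4-boranyl-2-(3,4-dimethoxyphenyl)oxolan-3-yl]methyl 3,4-dimethoxybenzoate (alkylborane) | COc1ccc(C(=O)OC[C@@H]2[C@@H](B)CO[C@@H]2c2ccc(OC)c(OC)c2)cc1OC | intermediate (not isolated)
10 | [(2S,3R,4R)-2-(3,4-dimethoxyphenyl)-4-hydroxyoxolan-3-yl]methyl 3,4-dimethoxybenzoate (aryl and CH2O cis, OH trans) | COc1ccc(C(=O)OC[C@@H]2[C@@H](O)CO[C@@H]2c2ccc(OC)c(OC)c2)cc1OC | intermediate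
11 | [(2S,3S)-2-(3,4-dimethoxyphenyl)-4-oxooxolan-3-yl]methyl 3,4-dimethoxybenzoate (2,3-cis) | COc1ccc(C(=O)OC[C@@H]2C(=O)CO[C@@H]2c2ccc(OC)c(OC)c2)cc1OC | intermediate
12 | [(2S,3R,4S)-2-(3,4-dimethoxyphenyl)-4-hydroxyoxolan-3-yl]methyl 3,4-dimethoxybenzoate (all-cis) | COc1ccc(C(=O)OC[C@@H]2[C@H](O)CO[C@@H]2c2ccc(OC)c(OC)c2)cc1OC | target

Total step count: 6. Longest linear sequence: 6 steps (1 to 12).

**Steps most likely to fail**

Step 1. Glycolaldehyde may be drained into self-aldol products through its own enamine, or the reversible oxa-Michael addition to the electron-rich iminium ion may not be trapped fast enough by the aldol closure, so that conversion and enantiomeric purity stay low. The fallback sets out from 1 and comes back to the route at 11. Compound 1 is combined, under the same amine with benzoic acid in CHCl3, with 1,3-dihydroxyacetone dimer F1. This ketone partner has an established oxa-Michael/aldol/hemiacetalisation cascade with enals, and its tertiary aldol hydroxyl cannot be lost. The cascade should give the cis-fused bicyclic lactol (3aS,6S,6aR)-6-(3,4-dimethoxyphenyl)tetrahydro-1H,3H-furo[3,4-c]furan-1,3a(4H)-diol F2. NaIO4 in aqueous THF cleaves the C(OH)–CH2OH glycol of the open form, the extra carbon leaving as formaldehyde, to give the enolised β-keto aldehyde (2S)-2-(3,4-dimethoxyphenyl)-4-oxooxolane-3-carbaldehyde F3. O-Acylation of its hydroxymethylene tautomer with 7 (pyridine, CH2Cl2, 0 °C) gives the enol ester [(2R)-2-(3,4-dimethoxyphenyl)-4-oxooxolan-3-ylidene]methyl 3,4-dimethoxybenzoate F4. Hydrogenation over rhodium on alumina (H2, EtOAc, 0 °C) should add hydrogen to C3 from the face opposite the aryl group and give ketone 11, from which step 6 follows.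

Step 4. Regio- or facial control of the B–H addition may be lost because of the electron-withdrawing allylic ester, borane may partly reduce the aryl ester, or the β-alkoxyborane may undergo β-elimination with ring opening. The fallback sets out from 6 and comes back at 10. The free alcohol 6 is hydroborated (excess BH3·THF, 0 °C; then NaBO3·4H2O) to the diol (3R,4R,5S)-5-(3,4-dimethoxyphenyl)-4-(hydroxymethyl)oxolan-3-ol F5. Its primary hydroxyl is then acylated selectively with 7 (2,4,6-collidine, CH2Cl2, −78 °C to 0 °C) to give 10.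

Step 5. Ketone 11 may epimerise at C3 to the more stable 2,3-trans isomer, lose the 3,4-dimethoxybenzoate by β-elimination, or suffer acyl migration in the alkoxide formed in step 6. The fallback sets out from 10 and comes back at 12, avoiding any ketone. Mitsunobu inversion of 10 with chloroacetic acid (PPh3, diisopropyl azodicarboxylate, toluene, 0 °C to rt) gives the inverted chloroacetate [(2S,3S,4S)-4-(2-chloroacetoxy)-2-(3,4-dimethoxyphenyl)oxolan-3-yl]methyl 3,4-dimethoxybenzoate F6. Thiourea and NaHCO3 in EtOH at 50 °C remove the chloroacetyl group chemoselectively to give 12.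

**Further compounds**

F1 | step 1 | 1,3-dihydroxyacetone dimer (2,5-bis(hydroxymethyl)-1,4-dioxane-2,5-diol) | OCC1(O)COC(O)(CO)CO1
F2 | step 1 | (3aS,6S,6aR)-6-(3,4-dimethoxyphenyl)tetrahydro-1H,3H-furo[3,4-c]furan-1,3a(4H)-diol (anomeric mixture) | OC1OC[C@@]2(O)CO[C@H](c3ccc(OC)c(OC)c3)[C@@H]12
F3 | step 1 | (2S)-2-(3,4-dimethoxyphenyl)-4-oxooxolane-3-carbaldehyde (enolised) | O=CC1C(=O)CO[C@@H]1c1ccc(OC)c(OC)c1
F4 | step 1 | [(2R)-2-(3,4-dimethoxyphenyl)-4-oxooxolan-3-ylidene]methyl 3,4-dimethoxybenzoate (E/Z mixture) | COc1ccc(C(=O)OC=C2C(=O)CO[C@@H]2c2ccc(OC)c(OC)c2)cc1OC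
F5 | step 4 | (3R,4R,5S)-5-(3,4-dimethoxyphenyl)-4-(hydroxymethyl)oxolan-3-ol | OC[C@@H]1[C@@H](O)CO[C@@H]1c1ccc(OC)c(OC)c1
F6 | step 5 | [(2S,3S,4S)-4-(2-chloroacetoxy)-2-(3,4-dimethoxyphenyl)oxolan-3-yl]methyl 3,4-dimethoxybenzoate | COc1ccc(C(=O)OC[C@@H]2[C@H](OC(=O)CCl)CO[C@@H]2c2ccc(OC)c(OC)c2)cc1OC
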